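**Assumption:** the oxiranes are taken to arise in nature by oxygen-atom transfer from an epoxygenase to the 8E double bond of an acyl chain that already carries the 4,6-diyne; the L-fructose-derived Shi ketone, sn-glycero-3-phosphocholine and phospholipase C are taken as catalogue items.

The target is 1,2-di-O-acyl-sn-glycerol (glycerol C2 = S) carrying two identical (8S,9S,13Z,15Z)-8,9-epoxyoctadeca-13,15-diene-4,6-diynoyl chains (trans-oxiranes).

## Retrosynthetic overview

1. Target 18 ⇐ phospholipase C cleavage of phosphatidylcholine 17 ⇐ double acylation of sn-glycero-3-phosphocholine 15 (glycerol stereocentre bought) with epoxy acid 14, used twice.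
2. 14 ⇐ Z-selective Wittig of epoxy phosphonium inner salt 10 with (Z)-pent-2-enal 12; the diene is installed after the oxirane because an electrophilic oxidant would attack the diene first.
3. 10 ⇐ direct oxygen-atom transfer (chiral dioxirane) to the 8E alkene of the unprotected enediyne zwitterion 9, with no hydroxyl directing group and no protecting group.
4. 9 ⇐ PPh3 + bromo enediyne acid 7 ⇐ Cadiot–Chodkiewicz coupling of enyne 4 (from 6-bromohex-1-yne 1) with bromoalkyne 6 (from pent-4-ynoic acid 5).
5. Ring order: the only ring-forming event is the oxirane closure giving 10; both oxiranes of 18 derive from it and enter together in the diacylation.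

## Route

**Step 1**
Reactants: 1 6-bromohex-1-yne
Product: 3 (E)-6-bromo-1-iodohex-1-ene, via alkenylzirconocene chloride 2 (not isolated)
Conditions: Cp2Zr(H)Cl (1.2 equiv), THF, rt, 30 min, dark; then I2 (1.2 equiv), 0 °C
Reagents that add atoms: iodine, II
Why: Hydrozirconation of the terminal alkyne is a syn, anti-Markovnikov addition giving the (E)-alkenylzirconocene, and iodinolysis of the C–Zr bond proceeds with retention, so the E geometry needed for the trans-oxirane is fixed here while the primary bromide is untouched (hydrozirconation–iodination).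

**Step 2**
Reactants: 3 (E)-6-bromo-1-iodohex-1-ene
Product: 4 (E)-8-bromooct-3-en-1-yne
Conditions: HC≡CMgBr (1.5 equiv), ZnBr2 (1.5 equiv), THF, 0 °C; then 3, Pd(PPh3)4 (3 mol%), 0 °C → rt, 3 h
Reagents that add atoms: ethynylmagnesium bromide, C#C[Mg]Br
Why: Negishi coupling of the alkenyl iodide with ethynylzinc bromide is stereoretentive and gives the terminal (E)-enyne directly without a silyl group, the alkyl bromide being inert to the palladium catalyst and to the organozinc at room temperature.

**Step 3**
Reactants: 5 pent-4-ynoic acid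
Product: 6 5-bromopent-4-ynoic acid
Conditions: Br2 (1.05 equiv), KOH (4 equiv), H2O, 0 °C, 2 h; then HCl to pH 2, 0 °C
Reagents that add atoms: bromine, BrBr
Why: Alkaline hypobromite brominates the acetylide of the terminal alkyne (Straus-type bromination) with the carboxylate as a spectator, and the absence of silver salts avoids cyclisation of the alkynoic acid to an enol lactone.

**Step 4**
Reactants: 4 (E)-8-bromooct-3-en-1-yne; 6 5-bromopent-4-ynoic acid
Product: 7 (E)-13-bromotridec-8-ene-4,6-diynoic acid
Conditions: CuCl (10 mol%), NH2OH·HCl (0.3 equiv), 30% aq n-BuNH2, MeOH, 0 °C, 45 min (6 added slowly); then citric acid to pH 3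
Reagents that add atoms: none
Why: Cadiot–Chodkiewicz coupling joins the copper acetylide of 4 with bromoalkyne 6 to give the unsymmetrical 1,3-diyne selectively, and the short reaction at 0 °C leaves the primary bromide and the E-alkene untouched.

**Step 5**
Reactants: 7 (E)-13-bromotridec-8-ene-4,6-diynoic acid
Product: 9 (E)-13-(triphenylphosphonio)tridec-8-ene-4,6-diynoate (inner salt), via phosphonium bromide 8 (not isolated)
Conditions: PPh3 (3 equiv), MeCN, 65 °C, 36 h, dark, Ar; Et2O trituration; then CH2Cl2/aq NaHCO3 (1.05 equiv) partition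
Reagents that add atoms: triphenylphosphine, c1ccc(cc1)P(c1ccccc1)c1ccccc1
Why: SN2 quaternisation of PPh3 by the primary bromide gives the phosphonium salt, and partition against NaHCO3 removes bromide to leave the halide-free phosphonium carboxylate, which matters because bromide would be oxidised by KHSO5 in the next step and because no free acid or halide then sits beside the later oxirane.

**Step 6 (key step)**
Reactants: 9 (E)-13-(triphenylphosphonio)tridec-8-ene-4,6-diynoate (inner salt)
Product: 10 7-{(2S,3S)-3-[4-(triphenylphosphonio)butyl]oxiran-2-yl}hepta-4,6-diynoate (inner salt)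
Conditions: L-fructose-derived Shi ketone (1,2:4,5-di-O-isopropylidene-β-L-erythro-2,3-hexodiulo-2,6-pyranose, 0.3 equiv), KHSO5 (as 2KHSO5·KHSO4·K2SO4, 1.5 equiv), K2CO3, MeCN/CH2(OMe)2 (1:2), aq Na2B4O7/Na2H2EDTA buffer, pH 10.5, −5 °C, 3 h
Reagents that add atoms: potassium peroxymonosulfate, [K+].[O-]S(=O)(=O)OO
Why: Shi asymmetric epoxidation, in which the chiral dioxirane transfers oxygen syn-stereospecifically through a spiro transition state to the E-alkene (alkynes, phosphonium and carboxylate are inert), and since the D-fructose-derived ketone gives (R,R)-epoxides from trans-disubstituted alkenes and trans-enynes its enantiomer sets both new stereocentres as (8S,9S) in a trans-oxirane.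

**Step 7**
Reactants: 11 (Z)-pent-2-en-1-ol
Product: 12 (Z)-pent-2-enal
Conditions: Dess–Martin periodinane (1.2 equiv), NaHCO3 (3 equiv), CH2Cl2, 0 °C, 40 min; cold filtration, solution used at once
Reagents that add atoms: none
Why: Buffered Dess–Martin oxidation converts the allylic alcohol into the enal under neutral conditions at 0 °C, so the Z geometry is kept provided the aldehyde is used immediately.

**Step 8**
Reactants: 10 7-{(2S,3S)-3-[4-(triphenylphosphonio)butyl]oxiran-2-yl}hepta-4,6-diynoate (inner salt); 12 (Z)-pent-2-enal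
Product: 14 (8S,9S,13Z,15Z)-8,9-epoxyoctadeca-13,15-diene-4,6-diynoic acid, via phosphonium ylide 13 (not isolated)
Conditions: NaN(SiMe3)2 (1.0 equiv), THF/DMPU (10:1), −78 °C, 20 min; then 12 (1.5 equiv), −78 → −30 °C, 2 h; aq NaH2PO4, 0 °C
Reagents that add atoms: none
Why: Z-selective Wittig olefination of a non-stabilised ylide under lithium-free, halide-free conditions at −78 °C forms the 13Z alkene kinetically through the cis-oxaphosphetane while the 15Z geometry is carried in from 12, and at this temperature the ylide neither opens the remote trans-oxirane nor touches the carboxylate.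

**Step 9**
Reactants: 14 (8S,9S,13Z,15Z)-8,9-epoxyoctadeca-13,15-diene-4,6-diynoic acid (3 equiv); 15 sn-glycero-3-phosphocholine (1 equiv, dried, on Celite)
Product: 17 1,2-bis[(8S,9S,13Z,15Z)-8,9-epoxyoctadeca-13,15-diene-4,6-diynoyl]-sn-glycero-3-phosphocholine, via 1-acyl lyso-phosphatidylcholine 16 (not isolated)
Conditions: DCC (3.3 equiv), DMAP (2 equiv), CHCl3 (ethanol-free), rt, 48 h, dark, Ar
Reagents that add atoms: none
Why: Steglich-type DCC/DMAP acylation esterifies the primary and then the secondary hydroxyl of the glycerophosphocholine under neutral conditions that spare the oxiranes, and the glycerol stereocentre is carried in unchanged from 15.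

**Step 10**
Reactants: 17 1,2-bis[(8S,9S,13Z,15Z)-8,9-epoxyoctadeca-13,15-diene-4,6-diynoyl]-sn-glycero-3-phosphocholine
Product: 18 1,2-di-O-[(8S,9S,13Z,15Z)-8,9-epoxyoctadeca-13,15-diene-4,6-diynoyl]-sn-glycerol (target)
Conditions: phospholipase C (Bacillus cereus), Et2O/Tris·HCl buffer pH 7.4, 25 °C, 3 h; chromatography on boric acid-treated silica, 4 °C
Reagents that add atoms: none
Why: Enzymatic phosphodiester hydrolysis cleaves the glycerol–phosphate P–O bond at neutral pH, so the C2 stereocentre and both esters are untouched and the 1,2-diacyl-sn-glycerol is released without the acid or base that would cause 1,2→1,3 acyl migration or oxirane opening.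

## Compound list

1 | 6-bromohex-1-yne | C#CCCCCBr | starting material
2 | [(E)-6-bromohex-1-en-1-yl]zirconocene chloride | [cH-]1cccc1.[cH-]1cccc1.Cl[Zr+2]/C=C/CCCCBr | intermediate
3 | (E)-6-bromo-1-iodohex-1-ene | BrCCCC/C=C/I | intermediate
4 | (E)-8-bromooct-3-en-1-yne | C#C/C=C/CCCCBr | intermediate
5 | pent-4-ynoic acid | C#CCCC(=O)O | starting material
6 | 5-bromopent-4-ynoic acid | BrC#CCCC(=O)O | intermediate
7 | (E)-13-bromotridec-8-ene-4,6-diynoic acid | OC(=O)CCC#CC#C/C=C/CCCCBr | intermediate
8 | [(E)-12-carboxydodec-5-ene-7,9-diyn-1-yl]triphenylphosphonium bromide | OC(=O)CCC#CC#C/C=C/CCCC[P+](c1ccccc1)(c1ccccc1)c1ccccc1.[Br-] | intermediate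
9 | (E)-13-(triphenylphosphonio)tridec-8-ene-4,6-diynoate, inner salt | [O-]C(=O)CCC#CC#C/C=C/CCCC[P+](c1ccccc1)(c1ccccc1)c1ccccc1 | intermediate
10 | 7-{(2S,3S)-3-[4-(triphenylphosphonio)butyl]oxiran-2-yl}hepta-4,6-diynoate, inner salt | [O-]C(=O)CCC#CC#C[C@@H]1O[C@H]1CCCC[P+](c1ccccc1)(c1ccccc1)c1ccccc1 | intermediate
11 | (Z)-pent-2-en-1-ol | CC/C=C\CO | starting material
12 | (Z)-pent-2-enal | CC/C=C\C=O | intermediate
13 | sodium 7-{(2S,3S)-3-[4-(triphenylphosphoranylidene)butyl]oxiran-2-yl}hepta-4,6-diynoate (ylide) | [Na+].[O-]C(=O)CCC#CC#C[C@@H]1O[C@H]1CCCC=P(c1ccccc1)(c1ccccc1)c1ccccc1 | intermediate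
14 | (8S,9S,13Z,15Z)-8,9-epoxyoctadeca-13,15-diene-4,6-diynoic acid, i.e. 7-{(2S,3S)-3-[(4Z,6Z)-nona-4,6-dien-1-yl]oxiran-2-yl}hepta-4,6-diynoic acid | CC/C=C\C=C/CCC[C@@H]1O[C@H]1C#CC#CCCC(=O)O | intermediate
15 | sn-glycero-3-phosphocholine, (R) | C[N+](C)(C)CCOP(=O)([O-])OC[C@H](O)CO | starting material
16 | 1-[(8S,9S,13Z,15Z)-8,9-epoxyoctadeca-13,15-diene-4,6-diynoyl]-sn-glycero-3-phosphocholine | CC/C=C\C=C/CCC[C@@H]1O[C@H]1C#CC#CCCC(=O)OC[C@H](COP(=O)([O-])OCC[N+](C)(C)C)O | intermediate
17 | 1,2-bis[(8S,9S,13Z,15Z)-8,9-epoxyoctadeca-13,15-diene-4,6-diynoyl]-sn-glycero-3-phosphocholine | CC/C=C\C=C/CCC[C@@H]1O[C@H]1C#CC#CCCC(=O)OC[C@H](COP(=O)([O-])OCC[N+](C)(C)C)OC(=O)CCC#CC#C[C@@H]1O[C@H]1CCC/C=C\C=C/CC | intermediate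
18 | 1,2-di-O-[(8S,9S,13Z,15Z)-8,9-epoxyoctadeca-13,15-diene-4,6-diynoyl]-sn-glycerol, glycerol C2 (S) | CC/C=C\C=C/CCC[C@@H]1O[C@H]1C#CC#CCCC(=O)OC[C@H](CO)OC(=O)CCC#CC#C[C@@H]1O[C@H]1CCC/C=C\C=C/CC | target

## Step count and risk

Total: 10 steps. Longest linear sequence: 8 steps (1, 2, 4, 5, 6, 8, 9, 10).

Expected stereochemical purity: the Shi step should give roughly 90–95% ee, so 10 should be recrystallised if it is crystalline, because diastereomers formed after the chain is doubled onto glycerol will not be separable.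

**Step 6 (most likely to fail).** The oxidation is run on a zwitterion: conversion of the electron-poor alkene may stall and isolation of the inner salt from the salt-laden buffer is untested. The fallback epoxidises a neutral ester before phosphorus is introduced. It sets out from 7 and comes back at 14. Esterify 7 with Me3SiCHN2/MeOH to methyl (E)-13-bromotridec-8-ene-4,6-diynoate F1. Epoxidise F1 with the same L-ketone/KHSO5 system to methyl 7-[(2S,3S)-3-(4-bromobutyl)oxiran-2-yl]hepta-4,6-diynoate F2. Quaternise with PPh3 in MeCN at 60 °C (no proton source, so bromide does not open the oxirane) to {4-[(2S,3S)-3-(7-methoxy-7-oxohepta-1,3-diyn-1-yl)oxiran-2-yl]butyl}triphenylphosphonium bromide F3. Wittig reaction with 12 (NaN(SiMe3)2, THF, −78 °C) gives methyl (8S,9S,13Z,15Z)-8,9-epoxyoctadeca-13,15-diene-4,6-diynoate F4, and LiOH in THF/H2O at 0 °C gives 14. This costs two extra steps.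

**Step 8.** The ylide sits four carbons from an oxirane (possible 5-exo opening if the mixture warms before the aldehyde is consumed), the inner salt may dissolve poorly at −78 °C, and 12 can isomerise. The fallback reverses the polarity so that the oxirane is on the electrophile and no Z-enal is needed. It sets out from 7 (and 11) and comes back at 14. Epoxidise the potassium salt of 7 under the step 6 conditions to 7-[(2S,3S)-3-(4-bromobutyl)oxiran-2-yl]hepta-4,6-diynoic acid F5. Oxidise the primary bromide with Me3NO in DMSO at rt (Ganem–Kornblum-type oxidation) to 7-[(2S,3S)-3-(4-oxobutyl)oxiran-2-yl]hepta-4,6-diynoic acid F6. Separately, Mitsunobu reaction of 11 with pyridine-2-thiol (PPh3, DIAD) gives 2-[(Z)-pent-2-en-1-ylsulfanyl]pyridine F7, and (NH4)6Mo7O24/H2O2 gives 2-[(Z)-pent-2-en-1-ylsulfonyl]pyridine F8. Julia-type olefination of F6 with the anion of F8 (KN(SiMe3)2, 2.2 equiv, toluene/THF, −78 °C → rt) gives 14; the 2-pyridyl sulfone is the variant reported to favour Z at the new bond of 1,3-dienes, but this selectivity is the weak point of the fallback.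

**Step 5.** The conjugated enediyne acid is heated with a nucleophilic phosphine for 36 h and may polymerise. The fallback puts phosphorus on a robust fragment and makes the C7–C8 bond instead of C5–C6. It sets out from 3 and 6 and comes back at 8. Heat 3 with PPh3 in MeCN at 80 °C (the alkenyl iodide is inert) to [(E)-6-iodohex-5-en-1-yl]triphenylphosphonium bromide F9. Couple 6 with ethynyltrimethylsilane under the step 4 conditions to 7-(trimethylsilyl)hepta-4,6-diynoic acid F10 and desilylate (K2CO3, MeOH, 0 °C) to hepta-4,6-diynoic acid F11. Sonogashira coupling of F9 with F11 (Pd(PPh3)2Cl2, CuI, i-Pr2NH, DMF, rt) gives 8 as a mixed bromide/iodide, and the NaHCO3 partition of step 5 then delivers 9; iodide must be washed out completely before step 6.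

## Further compounds

F1 | step 6 | methyl (E)-13-bromotridec-8-ene-4,6-diynoate | COC(=O)CCC#CC#C/C=C/CCCCBr
F2 | step 6 | methyl 7-[(2S,3S)-3-(4-bromobutyl)oxiran-2-yl]hepta-4,6-diynoate | COC(=O)CCC#CC#C[C@@H]1O[C@H]1CCCCBr
F3 | step 6 | {4-[(2S,3S)-3-(7-methoxy-7-oxohepta-1,3-diyn-1-yl)oxiran-2-yl]butyl}triphenylphosphonium bromide | COC(=O)CCC#CC#C[C@@H]1O[C@H]1CCCC[P+](c1ccccc1)(c1ccccc1)c1ccccc1.[Br-]
F4 | step 6 | methyl (8S,9S,13Z,15Z)-8,9-epoxyoctadeca-13,15-diene-4,6-diynoate | CC/C=C\C=C/CCC[C@@H]1O[C@H]1C#CC#CCCC(=O)OC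
F5 | step 8 | 7-[(2S,3S)-3-(4-bromobutyl)oxiran-2-yl]hepta-4,6-diynoic acid | OC(=O)CCC#CC#C[C@@H]1O[C@H]1CCCCBr
F6 | step 8 | 7-[(2S,3S)-3-(4-oxobutyl)oxiran-2-yl]hepta-4,6-diynoic acid | OC(=O)CCC#CC#C[C@@H]1O[C@H]1CCCC=O
F7 | step 8 | 2-[(Z)-pent-2-en-1-ylsulfanyl]pyridine | CC/C=C\CSc1ccccn1
F8 | step 8 | 2-[(Z)-pent-2-en-1-ylsulfonyl]pyridine | CC/C=C\CS(=O)(=O)c1ccccn1
F9 | step 5 | [(E)-6-iodohex-5-en-1-yl]triphenylphosphonium bromide | I/C=C/CCCC[P+](c1ccccc1)(c1ccccc1)c1ccccc1.[Br-]
F10 | step 5 | 7-(trimethylsilyl)hepta-4,6-diynoic acid | C[Si](C)(C)C#CC#CCCC(=O)O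
F11 | step 5 | hepta-4,6-diynoic acid | C#CC#CCCC(=O)O
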